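**Strategy.** Ring C of the upper (epigallocatechin gallate) unit is cut across O1–C2 and C3–C4. The chain O1–C8a–C4a–C4 of ring A is a latent o-quinone methide, and C2=C3 is a latent Z enol gallate whose ring B stabilises charge at C2. One catalytic asymmetric [4+2] union of a salicylaldehyde-derived methoxy o-quinone methide with the Z-styryl gallate closes ring C at O1–C2, sets C2 and C3 cis, delivers the 3-O-galloyl ester and leaves a 4-methoxy leaving group. Ionisation at C4 then joins C6 of a C8-brominated gallocatechin trans to the ester (4β→6). One hydrogenolysis removes all benzyl groups and bromine.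

Key step: step 6

Remark: flavan numbering is used (O1, C2, C3, C4, C4a, C5–C8, C8a; ring A = benzo ring, ring B = 2-aryl group, ring C = pyran ring); "upper unit" is the galloylated unit.
Remark: the acid catalyst of step 6 is used as the enantiomer that favours the (2R,3R) series.
Remark: C4 of 12 is ionised in step 7, so a C4 epimer of 12, if formed, converges to the same product.
Remark: compounds 1, 4, 6 and 8 are taken as commercial.

Step 1
Reactants: 1 (+)-gallocatechin
Product: 2 5,7,3',4',5'-penta-O-benzyl-(+)-gallocatechin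
Conditions: BnBr (5.5 equiv), K2CO3, DMF, 0 °C → rt, argon
Reagents that add atoms: benzyl bromide, BrCc1ccccc1
Why: Williamson etherification in which K2CO3 deprotonates only the five phenols, so the secondary 3-OH stays free and C2/C3 are untouched (inert atmosphere and low temperature limit autoxidation and base-induced opening of ring C).

Step 2
Reactants: 2 5,7,3',4',5'-penta-O-benzyl-(+)-gallocatechin
Product: 3 8-bromo-5,7,3',4',5'-penta-O-benzyl-(+)-gallocatechin
Conditions: NBS (1.0 equiv), CH2Cl2, −78 °C → 0 °C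
Reagents that add atoms: N-bromosuccinimide, O=C1CCC(=O)N1Br
Why: Electrophilic aromatic bromination should go to C8, the more accessible and more nucleophilic free position of ring A, which leaves C6 as the only nucleophilic carbon for step 7; no stereocenter is touched.

Step 3
Reactants: 4 2,4,6-trihydroxybenzaldehyde
Product: 5 4,6-bis(benzyloxy)-2-hydroxybenzaldehyde
Conditions: BnBr (2.05 equiv), K2CO3 (2.2 equiv), DMF, rt
Reagents that add atoms: benzyl bromide, BrCc1ccccc1
Why: Williamson etherification in which the para OH and one ortho OH are alkylated, while the remaining ortho OH, hydrogen-bonded to the formyl group, should stay free with two equivalents of halide.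

Step 4
Reactants: 6 3,4,5-tris(benzyloxy)benzaldehyde
Product: 7 1,2,3-tris(benzyloxy)-5-ethynylbenzene
Conditions: dimethyl (1-diazo-2-oxopropyl)phosphonate, K2CO3, MeOH/THF, rt
Reagents that add atoms: dimethyl (1-diazo-2-oxopropyl)phosphonate, CC(=O)C(=[N+]=[N-])P(=O)(OC)OC
Why: Seyferth–Gilbert homologation (Ohira–Bestmann modification): the diazomethylphosphonate anion formed in situ olefinates the aldehyde and the diazoalkene loses N2 with a 1,2-hydride shift to give the terminal alkyne under conditions that leave benzyl ethers intact.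

Step 5
Reactants: 7 1,2,3-tris(benzyloxy)-5-ethynylbenzene; 8 3,4,5-tris(benzyloxy)benzoic acid
Product: 9 (Z)-2-[3,4,5-tris(benzyloxy)phenyl]ethenyl 3,4,5-tris(benzyloxy)benzoate
Conditions: Ru(C4H7)2(Ph2P(CH2)4PPh2) [bis(2-methylallyl)ruthenium 1,4-bis(diphenylphosphino)butane complex] (2 mol %), toluene, 60 °C
Reagents that add atoms: none
Why: Ruthenium-catalysed anti-Markovnikov hydro-oxycarbonylation of a terminal alkyne, in which the carboxylate adds to the α-carbon of a ruthenium vinylidene and protonolysis should release the enol ester with Z geometry, the geometry that later becomes the 2,3-cis relationship.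

Step 6
Reactants: 5 4,6-bis(benzyloxy)-2-hydroxybenzaldehyde; 9 (Z)-2-[3,4,5-tris(benzyloxy)phenyl]ethenyl 3,4,5-tris(benzyloxy)benzoate
Product: 12 (2R,3R,4S)-5,7-bis(benzyloxy)-4-methoxy-2-[3,4,5-tris(benzyloxy)phenyl]chroman-3-yl 3,4,5-tris(benzyloxy)benzoate, via acetal 10 (not isolated), via o-quinone methide 11 (not isolated)
Conditions: HC(OMe)3 (2 equiv), 3,3'-bis(2,4,6-triisopropylphenyl)-1,1'-binaphthyl-2,2'-diyl N-triflylphosphoramide (10 mol %, whichever enantiomer delivers 12), 4 Å molecular sieves, CH2Cl2, −40 °C → 0 °C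
Reagents that add atoms: trimethyl orthoformate, COC(OC)OC
Why: Proposed new method: the acid converts acetal 10 into the methoxy o-quinone methide 11 (as its O-protonated aryl oxocarbenium ion, paired with the chiral phosphoramide anion and hydrogen-bonded to it through the ring A hydroxyl), and the Z enol ester 9 adds across O1=C8a–C4a=C4 in an asynchronous inverse-electron-demand [4+2] cycloaddition in which C3 bonds to C4 first and the developing C2 benzylic cation is captured by O1, the ring-closing O1–C2 bond. The closest known reaction types are the chiral Brønsted acid catalysed [4+2] cycloaddition of o-quinone methides with styrenes and the acid-catalysed three-component chroman synthesis from salicylaldehydes, trimethyl orthoformate and alkenes; an enol ester has not been used as the 2π partner in either, hence the label. Ring C is closed as a six-membered hetero-Diels–Alder adduct (4π O1=C8a–C4a=C4 plus 2π C2=C3). The 2,3-cis relationship should follow from suprafacial addition to the Z alkene, the absolute configuration (2R,3R) from face selection by the chiral counter-anion, and C4 (expected trans to the ester, methoxy in the inside position of 11) is inconsequential because it is ionised in step 7. The step needs regioselectivity (O1 to C2, not to C3), secured by the 3,4,5-tris(benzyloxy)phenyl group, which stabilises positive charge at C2 far better than the acyloxy group does at C3; it also needs ring closure to outrun C2–C3 bond rotation, which the hydrogen-bonded phenol held next to the cation should favour.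

Step 7
Reactants: 12 (2R,3R,4S)-5,7-bis(benzyloxy)-4-methoxy-2-[3,4,5-tris(benzyloxy)phenyl]chroman-3-yl 3,4,5-tris(benzyloxy)benzoate; 3 8-bromo-5,7,3',4',5'-penta-O-benzyl-(+)-gallocatechin
Product: 13 [5,7,3',4',5'-penta-O-benzyl-(−)-epigallocatechin 3-O-(3,4,5-tri-O-benzyl)gallate]-(4β→6)-[8-bromo-5,7,3',4',5'-penta-O-benzyl-(+)-gallocatechin]
Conditions: 3 (3 equiv), Me3SiOSO2CF3 (TMSOTf, 0.5 equiv), CH2Cl2, −78 → −30 °C; NaHCO3 (aq)
Reagents that add atoms: none
Why: Lewis-acid-mediated flavan-4-yl cation/arene condensation (Friedel–Crafts type, the standard proanthocyanidin coupling): TMSOTf ionises the C4–OMe bond, the 3-O-galloyl carbonyl should bridge the cation on the α-face (1,3-dioxolan-2-ylium) and C6 of 3, the only free ring A position, attacks from the β-face, setting C4 trans to the ester (4β).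

Step 8
Reactants: 13 [5,7,3',4',5'-penta-O-benzyl-(−)-epigallocatechin 3-O-(3,4,5-tri-O-benzyl)gallate]-(4β→6)-[8-bromo-5,7,3',4',5'-penta-O-benzyl-(+)-gallocatechin]
Product: 14 (−)-epigallocatechin 3-O-gallate-(4β→6)-(+)-gallocatechin (CNP0271447.2)
Conditions: H2 (1 atm), Pd(OH)2/C, Et3N (1.5 equiv), THF/MeOH/H2O, rt; filtration under argon, Sephadex LH-20
Reagents that add atoms: none
Why: Heterogeneous hydrogenolysis should cleave the thirteen benzyl ethers and, with Et3N as HBr scavenger, the aryl C–Br bond, while the gallate ester, the C4–C6 interflavan bond and all five stereocenters are unaffected.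

**Compound list**

1 | (+)-gallocatechin, (2R,3S)-2-(3,4,5-trihydroxyphenyl)chromane-3,5,7-triol | O[C@H]1Cc2c(O)cc(O)cc2O[C@@H]1c1cc(O)c(O)c(O)c1 | starting material
2 | 5,7,3',4',5'-penta-O-benzyl-(+)-gallocatechin, (2R,3S)-5,7-bis(benzyloxy)-2-[3,4,5-tris(benzyloxy)phenyl]chroman-3-ol | O[C@H]1Cc2c(OCc3ccccc3)cc(OCc3ccccc3)cc2O[C@@H]1c1cc(OCc2ccccc2)c(OCc2ccccc2)c(OCc2ccccc2)c1 | intermediate
3 | 8-bromo-5,7,3',4',5'-penta-O-benzyl-(+)-gallocatechin (2R,3S) | O[C@H]1Cc2c(OCc3ccccc3)cc(OCc3ccccc3)c(Br)c2O[C@@H]1c1cc(OCc2ccccc2)c(OCc2ccccc2)c(OCc2ccccc2)c1 | intermediate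
4 | 2,4,6-trihydroxybenzaldehyde | O=Cc1c(O)cc(O)cc1O | starting material
5 | 4,6-bis(benzyloxy)-2-hydroxybenzaldehyde | O=Cc1c(O)cc(OCc2ccccc2)cc1OCc1ccccc1 | intermediate
6 | 3,4,5-tris(benzyloxy)benzaldehyde | O=Cc1cc(OCc2ccccc2)c(OCc2ccccc2)c(OCc2ccccc2)c1 | starting material
7 | 1,2,3-tris(benzyloxy)-5-ethynylbenzene | C#Cc1cc(OCc2ccccc2)c(OCc2ccccc2)c(OCc2ccccc2)c1 | intermediate
8 | 3,4,5-tris(benzyloxy)benzoic acid | OC(=O)c1cc(OCc2ccccc2)c(OCc2ccccc2)c(OCc2ccccc2)c1 | starting material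
9 | (Z)-2-[3,4,5-tris(benzyloxy)phenyl]ethenyl 3,4,5-tris(benzyloxy)benzoate | O=C(O/C=C\c1cc(OCc2ccccc2)c(OCc2ccccc2)c(OCc2ccccc2)c1)c1cc(OCc2ccccc2)c(OCc2ccccc2)c(OCc2ccccc2)c1 | intermediate
10 | 3,5-bis(benzyloxy)-2-(dimethoxymethyl)phenol (acetal, not isolated) | COC(OC)c1c(O)cc(OCc2ccccc2)cc1OCc1ccccc1 | intermediate
11 | (6Z)-3,5-bis(benzyloxy)-6-(methoxymethylidene)cyclohexa-2,4-dien-1-one (o-quinone methide, not isolated) | CO/C=C1\C(=O)C=C(OCc2ccccc2)C=C1OCc1ccccc1 | intermediate
12 | (2R,3R,4S)-5,7-bis(benzyloxy)-4-methoxy-2-[3,4,5-tris(benzyloxy)phenyl]chroman-3-yl 3,4,5-tris(benzyloxy)benzoate (2,3-cis, 3,4-trans) | O=C(O[C@@H]1[C@@H](OC)c2c(OCc3ccccc3)cc(OCc3ccccc3)cc2O[C@@H]1c1cc(OCc2ccccc2)c(OCc2ccccc2)c(OCc2ccccc2)c1)c1cc(OCc2ccccc2)c(OCc2ccccc2)c(OCc2ccccc2)c1 | intermediate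
13 | [5,7,3',4',5'-penta-O-benzyl-(−)-epigallocatechin 3-O-(3,4,5-tri-O-benzyl)gallate]-(4β→6)-[8-bromo-5,7,3',4',5'-penta-O-benzyl-(+)-gallocatechin]; upper unit 2R,3R with the C4–C6 bond trans to the ester, lower unit 2R,3S | O=C(O[C@@H]1[C@@H](c2c(OCc4ccccc4)c(Br)c3c(c2OCc2ccccc2)C[C@H](O)[C@@H](c2cc(OCc4ccccc4)c(OCc4ccccc4)c(OCc4ccccc4)c2)O3)c2c(OCc3ccccc3)cc(OCc3ccccc3)cc2O[C@@H]1c1cc(OCc2ccccc2)c(OCc2ccccc2)c(OCc2ccccc2)c1)c1cc(OCc2ccccc2)c(OCc2ccccc2)c(OCc2ccccc2)c1 | intermediate
14 | (−)-epigallocatechin 3-O-gallate-(4β→6)-(+)-gallocatechin; upper unit (2R,3R,4S), lower unit (2R,3S) | O=C(O[C@@H]1[C@@H](c2c(O)cc3c(c2O)C[C@H](O)[C@@H](c2cc(O)c(O)c(O)c2)O3)c2c(O)cc(O)cc2O[C@@H]1c1cc(O)c(O)c(O)c1)c1cc(O)c(O)c(O)c1 | target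

**Step count.** Total: 8 steps. Longest linear sequence: 5 steps (6 → 7 → 9 → 12 → 13 → 14, steps 4–8).

**Steps most likely to fail**

Step 6 (Proposed new method). The process at risk is face selection by the chiral anion (low enantioselectivity). A stepwise cationic course could also lose the Z information, through C2–C3 rotation or bridging of the C2 cation by the ester before O1 closes. The oxocarbenium ion could also self-condense with ring A in a Friedel–Crafts reaction. The fallback uses known reaction types only and keeps the O1–C2 ring closure; it sets out from 5 and 7 and comes back at 12. Phenol 5 is silylated (t-BuMe2SiCl, imidazole, DMF) to 4,6-bis(benzyloxy)-2-(tert-butyldimethylsilyloxy)benzaldehyde F1. The lithium acetylide of 7 (n-BuLi, THF, −78 °C) adds to F1 to give the racemic propargylic alcohol F2. Ionic deoxygenation (Et3SiH, BF3·OEt2, CH2Cl2, −78 °C) gives the 1,3-diarylpropyne F3, and semihydrogenation (H2, Pd/CaCO3 poisoned with Pb(OAc)2, quinoline) gives the Z alkene F4. Shi asymmetric epoxidation for cis alkenes (glucose-derived oxazolidinone ketone of the appropriate antipode, KHSO5, K2CO3, MeCN/dimethoxymethane/H2O) gives the cis epoxide (2S,3R) F5. Desilylation (Bu4NF, AcOH) followed by catalytic camphorsulfonic acid lets the phenol open the epoxide 6-endo at the benzylic carbon with inversion; this closes O1–C2 and gives 5,7,3',4',5'-penta-O-benzyl-(−)-epigallocatechin F6. Esterification with 8 (DCC, DMAP, CH2Cl2) gives the octa-O-benzyl epigallocatechin gallate F7, and benzylic oxidation at C4 (DDQ, MeOH, CH2Cl2) should give 12.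

Step 7. The process at risk is self-condensation: ring A of a second molecule of 12 (C6/C8) may capture the C4 cation faster than the hindered, bromine-deactivated C6 of 3. The fallback sets out from 12 and comes back at 14. Ring A of 12 is blocked by dibromination (NBS, 2.1 equiv, CH2Cl2, −40 °C) to give the 6,8-dibromide F8, which can no longer act as a nucleophile. F8 is ionised with stoichiometric TMSOTf in the presence of 3 to give the tribromo (4β→6) dimer F9. Under the conditions of step 8 the three bromines leave together with the benzyl groups to give 14.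

Step 5. The process at risk is erosion of the Z geometry or Markovnikov addition of the acid to the alkyne. The fallback sets out from 7 (with 8) and comes back at 9. Rhodium-catalysed trans-hydroboration of 7 ([RhCl(C8H12)]2, P(i-Pr)3, Et3N, pinacolborane, cyclohexane, rt) gives the (Z)-alkenyl pinacol boronate F10. KHF2 (MeOH/H2O) converts it into the potassium (Z)-alkenyltrifluoroborate F11. Copper-catalysed oxidative C–O coupling with acid 8 (Cu(OAc)2, DMAP, 4 Å molecular sieves, O2, CH2Cl2) forms the enol ester with retention of alkene geometry to give 9.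

**Further compounds**

F1 | step 6 | 4,6-bis(benzyloxy)-2-(tert-butyldimethylsilyloxy)benzaldehyde | O=Cc1c(O[Si](C)(C)C(C)(C)C)cc(OCc2ccccc2)cc1OCc1ccccc1
F2 | step 6 | racemic 1-[4,6-bis(benzyloxy)-2-(tert-butyldimethylsilyloxy)phenyl]-3-[3,4,5-tris(benzyloxy)phenyl]prop-2-yn-1-ol | OC(C#Cc1cc(OCc2ccccc2)c(OCc2ccccc2)c(OCc2ccccc2)c1)c1c(O[Si](C)(C)C(C)(C)C)cc(OCc2ccccc2)cc1OCc1ccccc1
F3 | step 6 | tert-butyl{3,5-bis(benzyloxy)-2-[3-(3,4,5-tris(benzyloxy)phenyl)prop-2-yn-1-yl]phenoxy}dimethylsilane | CC(C)(C)[Si](C)(C)Oc1cc(OCc2ccccc2)cc(OCc2ccccc2)c1CC#Cc1cc(OCc2ccccc2)c(OCc2ccccc2)c(OCc2ccccc2)c1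
F4 | step 6 | (Z)-alkene, tert-butyl{3,5-bis(benzyloxy)-2-[(2Z)-3-(3,4,5-tris(benzyloxy)phenyl)prop-2-en-1-yl]phenoxy}dimethylsilane | CC(C)(C)[Si](C)(C)Oc1cc(OCc2ccccc2)cc(OCc2ccccc2)c1C/C=C\c1cc(OCc2ccccc2)c(OCc2ccccc2)c(OCc2ccccc2)c1
F5 | step 6 | cis epoxide, (2S,3R)-2-[3,4,5-tris(benzyloxy)phenyl]-3-{[4,6-bis(benzyloxy)-2-(tert-butyldimethylsilyloxy)phenyl]methyl}oxirane | CC(C)(C)[Si](C)(C)Oc1cc(OCc2ccccc2)cc(OCc2ccccc2)c1C[C@H]1O[C@H]1c1cc(OCc2ccccc2)c(OCc2ccccc2)c(OCc2ccccc2)c1
F6 | step 6 | 5,7,3',4',5'-penta-O-benzyl-(−)-epigallocatechin (2R,3R) | O[C@@H]1Cc2c(OCc3ccccc3)cc(OCc3ccccc3)cc2O[C@@H]1c1cc(OCc2ccccc2)c(OCc2ccccc2)c(OCc2ccccc2)c1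
F7 | step 6 | 5,7,3',4',5'-penta-O-benzyl-(−)-epigallocatechin 3-O-(3,4,5-tri-O-benzyl)gallate (2R,3R) | O=C(O[C@@H]1Cc2c(OCc3ccccc3)cc(OCc3ccccc3)cc2O[C@@H]1c1cc(OCc2ccccc2)c(OCc2ccccc2)c(OCc2ccccc2)c1)c1cc(OCc2ccccc2)c(OCc2ccccc2)c(OCc2ccccc2)c1
F8 | step 7 | 6,8-dibromo derivative of 12 (same configuration at C2, C3 and C4) | O=C(O[C@@H]1[C@@H](OC)c2c(OCc3ccccc3)c(Br)c(OCc3ccccc3)c(Br)c2O[C@@H]1c1cc(OCc2ccccc2)c(OCc2ccccc2)c(OCc2ccccc2)c1)c1cc(OCc2ccccc2)c(OCc2ccccc2)c(OCc2ccccc2)c1
F9 | step 7 | 6,8-dibromo (upper unit) analogue of 13, the tribromo (4β→6) dimer | O=C(O[C@@H]1[C@@H](c2c(OCc4ccccc4)c(Br)c3c(c2OCc2ccccc2)C[C@H](O)[C@@H](c2cc(OCc4ccccc4)c(OCc4ccccc4)c(OCc4ccccc4)c2)O3)c2c(OCc3ccccc3)c(Br)c(OCc3ccccc3)c(Br)c2O[C@@H]1c1cc(OCc2ccccc2)c(OCc2ccccc2)c(OCc2ccccc2)c1)c1cc(OCc2ccccc2)c(OCc2ccccc2)c(OCc2ccccc2)c1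
F10 | step 5 | 2-{(Z)-2-[3,4,5-tris(benzyloxy)phenyl]ethenyl}-4,4,5,5-tetramethyl-1,3,2-dioxaborolane | CC1(C)OB(/C=C\c2cc(OCc3ccccc3)c(OCc3ccccc3)c(OCc3ccccc3)c2)OC1(C)C
F11 | step 5 | potassium trifluoro{(Z)-2-[3,4,5-tris(benzyloxy)phenyl]ethenyl}borate | [K+].F[B-](F)(F)/C=C\c1cc(OCc2ccccc2)c(OCc2ccccc2)c(OCc2ccccc2)c1
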